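No rate constant is given, so we begin with a subtraction, which needs none.

common to all: left-handed substrate 10 mM; right-handed substrate 10 mM; gas 0.51 mM (held)
- oak: free catalyst 0.1 mol%; impurity 3.6 µM; run made earlier
- larch: free catalyst 0.1 mol%; impurity 5.4 µM; run made earlier
- alder: free catalyst 0.05 mol%; impurity 7.2 µM; run made earlier
- flask: free catalyst 0.1 mol%; impurity 7.2 µM; time 8.0 h

- oak (time / h: left-handed product / %, right-handed product / %): 1.33: 2.9, 6.1; 2.50: 8.3, 10.7; 4.00: 15.0, 16.5; 5.00: 18.7, 20.9
- larch (time / h: left-handed product / %, right-handed product / %): 0.667: 2.5, 2.2; 1.50: 3.6, 6.7; 3.00: 7.7, 10.0; 5.00: 15.0, 15.7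
- alder (time / h: left-handed product / %, right-handed product / %): 0.417: 1.4, 1.5; 0.833: 0, 0; 2.00: 0, 0; 5.00: 0, 0

(readings scatter by 1 percentage point)

- free catalyst is single-handed; left-handed substrate and right-handed substrate are mirror images of each other, charged as a racemate, each of them at the stated concentration
- at the start none of partner is dissolved
- the numbers in the tables scatter by 1 percentage point (one standard deviation)
- steps under discussion: free catalyst + left-handed substrate <-> catalyst intermediate A; free catalyst + right-handed substrate <-> catalyst intermediate B; partner + catalyst intermediate A -> free catalyst + left-handed product; partner + catalyst intermediate B -> free catalyst + right-handed product; left-handed product <-> right-handed product; gas <-> partner; free catalyst + impurity -> spent catalyst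
- an excess is the difference of the two amounts in percent of their sum
- an excess is below zero if the other one leads

1. excess of left-handed product over right-handed product in the product at 50 min
2. excess of left-handed product over right-handed product in the product at 8.0 h
3. part of the left-handed substrate and right-handed substrate charged together that has reacted at 8.0 h

Alder has 5.00 µM of free catalyst against 7.2 µM of impurity, and from 0.833 h on it reads 0%. So we let impurity kill free catalyst one for one. That leaves 6.40 µM in oak, 4.60 µM in larch and 2.80 µM in the flask: the live catalyst L, the catalyst charged less the impurity.

One dead run proves little, though. Oak and larch were charged with the same catalyst, so we test L on them through the turnover N, product made per live catalyst per hour up to 5.00 h. Oak gives 247 h⁻¹ and larch 267 h⁻¹, close enough to keep L.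

Can N be frozen while substrate falls? Oak has 19.0% at 2.50 h and twice that at 5.00 h, which reads as zero order in substrate.

But N as read rises from oak to larch, as L falls. At a scatter of 1 percentage point that proves nothing, yet partner comes from the gas, and a busier flask may hold less of it. So we carry the trend on to the flask: we take N as 286 h⁻¹ and expect 32.1% reacted by 8.0 h.

In oak and larch the lead of right-handed product shows no growth with time. Averaged over their readings it is 0.343 pp µM⁻¹ of L, so we expect the flask to hold 0.96 points. That gives −2.99% at 8.0 h and −28.8% at 50 min. We hold the early size high, since larch at 0.667 h shows no lead yet.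

The forecast, less generous on conversion than we are, says −28%, −3.3% and 29%: “This is zero order in substrate”.

The flask gives −22.4%, −1.50% and 35.9%.

    free catalyst + left-handed substrate ⇌ catalyst intermediate A (K = 40.5 M⁻¹, k = 2.10 × 10⁵ M⁻¹ min⁻¹)
    free catalyst + right-handed substrate ⇌ catalyst intermediate B (K = 648 M⁻¹, k = 48600 M⁻¹ min⁻¹)
    partner + catalyst intermediate A → free catalyst + left-handed product (k = 44800 M⁻¹ min⁻¹)
    partner + catalyst intermediate B → free catalyst + right-handed product (k = 16400 M⁻¹ min⁻¹)
    left-handed product ⇌ right-handed product (k = 0.0326 min⁻¹)
    gas ⇌ partner, rate k6*(csat - [partner]) (kL = 0.0966 min⁻¹)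
    free catalyst + impurity → spent catalyst (k = 18500 M⁻¹ s⁻¹)

The flask holds 72.0% of its catalyst as spent catalyst, and L left 72.0% of it dead. Its turnover, averaged over 8.0 h, comes to 320 h⁻¹, higher than the figures read from oak and larch up to 5.00 h. With 0.4 mol% of free catalyst in the neighbour, L is 32.8 µM, so the dead share is 18.0%, and spent catalyst there reads 18.0%. At oak's turnover that L asks for 64.8 mM of product over 8.0 h, against 20.0 mM of substrate charged. The neighbour reacted 91.2% of the two substrates charged together, with 8.79% of left-handed substrate and 0% of right-handed substrate standing at the end.

Readings and results are calculated on assumed constants; the scatter is artificial.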